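**Retrosynthetic overview**

- The target comes from 2-icosyl-5,7-dimethoxychromone by cleavage of the two aryl methyl ethers at C5 and C7.
- The plan rests on the pyranone ring O1–C2–C3–C4–C4a–C8a: a phenol oxygen (O1 on C8a), a carbonyl carbon (C4 on C4a) and a two-carbon unit C3–C2 with the C20 chain on C2, all attached to the C4a–C8a edge of a phloroglucinol-type benzene ring.
- Key disconnection: C4a–C4, C4–C3 and O1–C2, giving 2-iodo-3,5-dimethoxyphenol, carbon monoxide and docos-1-yne (Pd-catalysed carbonylative alkynylation, then amine-relayed 6-endo closure).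
- The iodophenol comes from 3,5-dimethoxyphenol by iodination between OH and OMe; docos-1-yne comes from 1-bromoicosane and lithium acetylide.
- Ring order: the benzene ring is bought with its three oxygens in place; the pyranone is the only ring formed, in the key step.

Key step: step 3

Remark: the target has no stereocentre and no stereogenic double bond or axis, so it is achiral and a single compound; no step has to set configuration.

**Route**

Step 1
Reactants: 1 3,5-dimethoxyphenol
Product: 2 2-iodo-3,5-dimethoxyphenol
Conditions: NIS (1.0 equiv, added slowly), CH2Cl2, −20 → 0 °C, dark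
Reagents that add atoms: N-iodosuccinimide, O=C1CCC(=O)N1I
Why: Electrophilic aromatic iodination, in which the two equivalent positions between OH and OMe should be preferred over C4 (buttressed between two methoxy groups, like C2 of 1,3-dimethoxybenzene) and the phenolic OH can hydrogen-bond to NIS in CH2Cl2 and deliver iodine to its own ortho carbon; slow addition of one equivalent at low temperature limits the 2,6-diiodide, and the minor 4-iodo isomer is removed by chromatography.

Step 2
Reactants: 3 1-bromoicosane; 4 lithium acetylide ethylenediamine complex (1.5 equiv)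
Product: 5 docos-1-yne
Conditions: DMSO/THF, 10 °C → rt; H2O quench
Reagents that add atoms: none
Why: SN2 alkylation of a terminal acetylide by an unbranched primary bromide in DMSO, the standard use of this complex, with THF keeping the waxy C20 bromide in solution and the excess of acetylide suppressing double alkylation.

Step 3
Reactants: 2 2-iodo-3,5-dimethoxyphenol; 5 docos-1-yne (1.2 equiv); 6 carbon monoxide
Product: 9 2-icosyl-5,7-dimethoxy-4H-chromen-4-one, via aryl ynone 7 (not isolated), via beta-aminoenone 8 (not isolated)
Conditions: PdCl2(dppf) (5 mol %), CO (20 atm), Et2NH (solvent and base), 120 °C, autoclave, no copper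
Reagents that add atoms: diethylamine, CCNCC (its atoms are carried only in intermediate 8 and leave again on ring closure)
Why: Pd(0) inserts into the C–I bond of 2, CO insertion gives an aroyl-palladium(II) species, and amine-assisted alkynylation with 5 followed by reductive elimination gives ynone 7, which forms C4a–C4 and C4–C3. Et2NH then adds to the ynone to give β-aminoenone 8 (drawn E; either geometry closes), and the ortho phenol attacks the amino-bearing carbon and expels Et2NH, which forms O1–C2. The closest known reaction type is the Pd-catalysed carbonylative Sonogashira coupling and cyclisation of 2-iodophenols with terminal alkynes, aliphatic ones included, in a secondary amine to give chromones. The pyranone, the one ring closed, forms by 6-endo attack of oxygen on C2 (6-endo-dig counted on 7, carried out as 6-endo-trig addition–elimination on 8), and no stereocentre arises. Carbonylation must outrun direct alkynylation (which would lead to a benzofuran); this is secured by the CO pressure, the absence of copper and the chelating ligand, acyl migration being fast for an electron-rich, doubly ortho-substituted aryl–palladium. The 6-endo closure must outrun 5-exo closure to an aurone; this is secured because C3 in 8 is no longer electrophilic, while the 5,7-dioxygenation pattern is fixed beforehand by the iodine of 2 lying between OH and OMe.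

Step 4
Reactants: 9 2-icosyl-5,7-dimethoxy-4H-chromen-4-one
Product: 10 5,7-dihydroxy-2-icosyl-4H-chromen-4-one
Conditions: BBr3 (6 equiv), CH2Cl2, −78 °C → rt (reflux if needed); then H2O
Reagents that add atoms: none
Why: Lewis-acid cleavage of aryl methyl ethers, in which BBr3 coordinates each ether oxygen and bromide removes the methyl group by SN2; the C5 ether is helped by chelation to the C4 carbonyl and the C7 ether by excess reagent and warming, while the pyranone and the alkyl chain are inert and the B–O bonds are hydrolysed on work-up.

**Compound list**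

1 | 3,5-dimethoxyphenol | COc1cc(O)cc(OC)c1 | starting material
2 | 2-iodo-3,5-dimethoxyphenol | COc1cc(O)c(I)c(OC)c1 | intermediate
3 | 1-bromoicosane | CCCCCCCCCCCCCCCCCCCCBr | starting material
4 | lithium acetylide ethylenediamine complex | [Li]C#C.NCCN | starting material
5 | docos-1-yne | C#CCCCCCCCCCCCCCCCCCCCC | intermediate
6 | carbon monoxide | [C-]#[O+] | starting material
7 | 1-(2-hydroxy-4,6-dimethoxyphenyl)tricos-2-yn-1-one | CCCCCCCCCCCCCCCCCCCCC#CC(=O)c1c(O)cc(OC)cc1OC | intermediate (not isolated)
8 | (E)-3-(diethylamino)-1-(2-hydroxy-4,6-dimethoxyphenyl)tricos-2-en-1-one | CCCCCCCCCCCCCCCCCCCC/C(N(CC)CC)=C\C(=O)c1c(O)cc(OC)cc1OC | intermediate (not isolated)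
9 | 2-icosyl-5,7-dimethoxy-4H-chromen-4-one | CCCCCCCCCCCCCCCCCCCCc1cc(=O)c2c(OC)cc(OC)cc2o1 | intermediate
10 | 5,7-dihydroxy-2-icosyl-4H-chromen-4-one | CCCCCCCCCCCCCCCCCCCCc1cc(=O)c2c(O)cc(O)cc2o1 | target

**Step count**

Total steps: 4 (convergent; steps 1 and 2 are independent one-step branches).
Longest linear sequence: 3 steps (1 → 3 → 4, or equally 2 → 3 → 4).

**Steps most likely to fail**

1. Step 3 (key step). Direct, non-carbonylative alkynylation followed by 5-endo closure to a benzofuran may outrun CO insertion. Oxidative addition at the electron-rich C–I bond flanked by OH and OMe may be slow enough for reductive deiodination to take over. The ynone may also close 5-exo before the amine has added.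
Fallback without carbonylation, setting out from docos-1-yne 5 and rejoining the route at ynone 7 and then 9. Compound 5 is deprotonated with n-BuLi (THF, −20 °C) to lithium docos-1-yn-1-ide F1. About 2.3 equiv of it are added at −78 → 0 °C to commercial 2-hydroxy-4,6-dimethoxybenzaldehyde (COc1cc(O)c(C=O)c(OC)c1); the first equivalent is consumed by the phenol and that alkyne is recovered. Quenching with aqueous NH4Cl gives racemic 1-(2-hydroxy-4,6-dimethoxyphenyl)tricos-2-yn-1-ol F2, which is acid-sensitive and is used crude. Activated MnO2 (CH2Cl2, rt) oxidises the benzylic, propargylic alcohol to ynone 7, now isolated. Et2NH in EtOH (rt → reflux) then takes 7 by way of 8 to chromone 9 through the same amine addition–elimination closure.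

2. Step 1. Electrophilic attack at C4 (para to OH) and over-iodination may compete with attack at C2, leaving isomers that are hard to separate.
Fallback by directed ortho-metalation, setting out from 1 and coming back at 2. Carbamoylation (Et2NCOCl, K2CO3, MeCN, reflux) gives 3,5-dimethoxyphenyl N,N-diethylcarbamate F3. s-BuLi/TMEDA (THF, −78 °C) lithiates the position flanked by the carbamate, the strongest director present, and a methoxy group, giving [2-(diethylcarbamoyloxy)-4,6-dimethoxyphenyl]lithium F4. Quenching at −78 °C with I2, before anionic Fries rearrangement can set in, gives 2-iodo-3,5-dimethoxyphenyl N,N-diethylcarbamate F5. Hydrolysis (NaOH, EtOH/H2O, reflux; acid work-up) releases 2.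

3. Step 4. The C7 ether lacks the carbonyl chelation that helps C5, so cleavage may stall at the mono-phenol, and forcing it may erode the material.
Fallback by a change of protecting group, setting out from docos-1-yne 5 and coming back at target 10. Commercial 3,5-bis(benzyloxy)phenol (Oc1cc(OCc2ccccc2)cc(OCc2ccccc2)c1) is iodinated as in step 1 (NIS, CH2Cl2) to 3,5-bis(benzyloxy)-2-iodophenol F6. This is taken with 5 and 6 through the conditions of step 3, by way of 1-[2,4-bis(benzyloxy)-6-hydroxyphenyl]tricos-2-yn-1-one F7 and (E)-1-[2,4-bis(benzyloxy)-6-hydroxyphenyl]-3-(diethylamino)tricos-2-en-1-one F8, neither isolated, to 5,7-bis(benzyloxy)-2-icosyl-4H-chromen-4-one F9. Hydrogenolysis (H2 1 atm, Pd/C, EtOAc/THF, rt), stopped after uptake of two equivalents so that the C2=C3 bond of the vinylogous ester is kept, gives 10.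

**Further compounds**

F1 | step 3 | lithium docos-1-yn-1-ide | [Li]C#CCCCCCCCCCCCCCCCCCCCC
F2 | step 3 | 1-(2-hydroxy-4,6-dimethoxyphenyl)tricos-2-yn-1-ol (racemic) | CCCCCCCCCCCCCCCCCCCCC#CC(O)c1c(O)cc(OC)cc1OC
F3 | step 1 | 3,5-dimethoxyphenyl N,N-diethylcarbamate | CCN(CC)C(=O)Oc1cc(OC)cc(OC)c1
F4 | step 1 | [2-(diethylcarbamoyloxy)-4,6-dimethoxyphenyl]lithium | [Li]c1c(OC(=O)N(CC)CC)cc(OC)cc1OC
F5 | step 1 | 2-iodo-3,5-dimethoxyphenyl N,N-diethylcarbamate | CCN(CC)C(=O)Oc1cc(OC)cc(OC)c1I
F6 | step 4 | 3,5-bis(benzyloxy)-2-iodophenol | Oc1cc(OCc2ccccc2)cc(OCc2ccccc2)c1I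
F7 | step 4 | 1-[2,4-bis(benzyloxy)-6-hydroxyphenyl]tricos-2-yn-1-one | CCCCCCCCCCCCCCCCCCCCC#CC(=O)c1c(O)cc(OCc2ccccc2)cc1OCc1ccccc1
F8 | step 4 | (E)-1-[2,4-bis(benzyloxy)-6-hydroxyphenyl]-3-(diethylamino)tricos-2-en-1-one | CCCCCCCCCCCCCCCCCCCC/C(N(CC)CC)=C\C(=O)c1c(O)cc(OCc2ccccc2)cc1OCc1ccccc1
F9 | step 4 | 5,7-bis(benzyloxy)-2-icosyl-4H-chromen-4-one | CCCCCCCCCCCCCCCCCCCCc1cc(=O)c2c(OCc3ccccc3)cc(OCc3ccccc3)cc2o1
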